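The route rests on disconnecting C7–C8 of the nine-membered carbocycle (caryophyllene numbering), the bond between ring methylene C7 and the methylidene-bearing sp2 carbon C8. A one-pot 9-BBN hydroboration/intramolecular B-alkyl Suzuki–Miyaura coupling closes this ring last and creates the exocyclic C8=CH2 in the same operation. It exploits the 1,1-disubstituted alkene of the nine-membered ring and the gauche pre-organisation imposed by the trans-fused pyran (C4–C5) and the trans-cyclobutane (C1–C9). The precursor is the complete acylphloroglucinol-fused dihydropyran carrying a vinyl group at C5 and, on the C4 side chain, the cyclobutane with a 1-bromovinyl group at C9; its pyran stereocentres come from Sharpless epoxidation and anti vinyl-cuprate opening.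

Key step: step 14

Remark: terpenoid carbons carry β-caryophyllene numbers (C1 and C9 cyclobutane CH, C4 the O-bearing quaternary carbon, C5 its CH neighbour, C8 the methylidene carbon, C12 its exocyclic CH2); C1' is the CH2 between C5 and ring A; the triketone unit is written as the enol tautomer of the target SMILES.

Step 1
Reactants: 1 cyclohex-2-en-1-one; 2 2-methylpropene (isobutene)
Product: 4 (1R,6R)-7,7-dimethylbicyclo[4.2.0]octan-2-one, via trans-fused photoadduct 3 (not isolated)
Conditions: AlBr3-activated chiral B-aryl oxazaborolidine from α,α-diarylprolinol (50 mol%, the enantiomer that gives the 6R adduct), CH2Cl2, hν (366 nm), −75 °C; then basic Al2O3, rt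
Reagents that add atoms: none
Why: Enone–alkene [2+2] photocycloaddition in which the Lewis acid binds the enone carbonyl and shields one face of the β-carbon, so that head-to-tail addition of isobutene should set C6 (the later cyclobutane C1) as R, while basic alumina epimerises the α-carbon of any trans-fused adduct to the stable cis ring fusion.

Step 2
Reactants: 4 (1R,6R)-7,7-dimethylbicyclo[4.2.0]octan-2-one
Product: 6 (1R,6R)-7,7-dimethylbicyclo[4.2.0]oct-2-en-2-yl trifluoromethanesulfonate, via lithium enolate 5 (not isolated)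
Conditions: LiN(iPr)2, THF, −78 °C; PhNTf2, −78 to 0 °C
Reagents that add atoms: N-phenylbis(trifluoromethanesulfonimide), O=S(=O)(N(c1ccccc1)S(=O)(=O)C(F)(F)F)C(F)(F)F
Why: Kinetic deprotonation should occur at the C3 methylene and not at the ring-fusion methine, and O-triflation of the enolate fixes the double bond at C2=C3 without touching C1 or C6.

Step 3
Reactants: 6 (1R,6R)-7,7-dimethylbicyclo[4.2.0]oct-2-en-2-yl trifluoromethanesulfonate
Product: 7 (1R,6R)-2,7,7-trimethylbicyclo[4.2.0]oct-2-ene
Conditions: MeMgBr, Fe(acac)3 (5 mol%), THF/NMP, −20 to 0 °C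
Reagents that add atoms: methylmagnesium bromide, C[Mg]Br
Why: Iron-catalysed Kumada-type cross-coupling replaces the alkenyl triflate by methyl without moving the double bond, giving the trisubstituted alkene whose two carbons become the acetyl and the aldehyde carbon.

Step 4
Reactants: 7 (1R,6R)-2,7,7-trimethylbicyclo[4.2.0]oct-2-ene
Product: 9 3-[(1R,4R)-4-acetyl-2,2-dimethylcyclobutyl]propanal (cis), via secondary ozonide 8 (not isolated)
Conditions: O3, CH2Cl2, −78 °C; then Me2S, −78 °C to rt
Reagents that add atoms: ozone, [O-][O+]=O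
Why: Ozonolysis with reductive work-up cleaves the only C=C bond to the methyl ketone (C8 with the future C12) and the aldehyde (future C4) and leaves both cyclobutane stereocentres untouched.

Step 5
Reactants: 9 3-[(1R,4R)-4-acetyl-2,2-dimethylcyclobutyl]propanal
Product: 11 1-[(1S,2R)-2-(but-3-yn-1-yl)-3,3-dimethylcyclobutyl]ethan-1-one (trans), via cis-alkynyl ketone 10 (not isolated)
Conditions: dimethyl (1-diazo-2-oxopropyl)phosphonate, K2CO3, MeOH, 0 °C to rt; then NaOMe (cat.), rt
Reagents that add atoms: dimethyl (1-diazo-2-oxopropyl)phosphonate, COP(=O)(OC)C(=[N+]=[N-])C(C)=O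
Why: Ohira–Bestmann (Seyferth–Gilbert) homologation converts only the aldehyde into the terminal alkyne C4≡C5, and basic methanol then epimerises the acetyl-bearing carbon C9 to the thermodynamically preferred trans-1,2-disubstituted cyclobutane, which sets C9 as S relative to the fixed C1.

Step 6
Reactants: 11 1-[(1S,2R)-2-(but-3-yn-1-yl)-3,3-dimethylcyclobutyl]ethan-1-one
Product: 12 (1S,2R)-1-(1-bromoethenyl)-2-(but-3-yn-1-yl)-3,3-dimethylcyclobutane
Conditions: (PhO)3P, Br2, CH2Cl2, −60 °C; then 11, Et3N, −60 °C to reflux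
Reagents that add atoms: bromine, BrBr
Why: The triphenyl phosphite–bromine vinyl halide synthesis converts the methyl ketone through the gem-dibromide into the 2-bromoalkene, elimination towards the methyl group being favoured over a strained alkylidenecyclobutane, and the alkyne should be inert because no free Br2 remains once (PhO)3PBr2 has formed.

Step 7
Reactants: 12 (1S,2R)-1-(1-bromoethenyl)-2-(but-3-yn-1-yl)-3,3-dimethylcyclobutane
Product: 14 (2E)-5-[(1R,4S)-4-(1-bromoethenyl)-2,2-dimethylcyclobutyl]-3-methylpent-2-en-1-ol, via alkenyl(dimethyl)alane 13 (not isolated)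
Conditions: AlMe3, Cp2ZrCl2 (20 mol%), CH2Cl2, 0 °C to rt; then (CH2O)n, THF, rt
Reagents that add atoms: trimethylaluminium, C[Al](C)C; formaldehyde (as paraformaldehyde), C=O
Why: Negishi zirconium-catalysed carboalumination adds methyl and aluminium syn across the terminal alkyne with methyl at the internal carbon C4, and trapping of the alkenylalane with formaldehyde with retention fixes the E geometry of C4=C5 on which the C4/C5 relative configuration depends.

Step 8
Reactants: 14 (2E)-5-[(1R,4S)-4-(1-bromoethenyl)-2,2-dimethylcyclobutyl]-3-methylpent-2-en-1-ol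
Product: 15 [(2R,3R)-3-{2-[(1R,4S)-4-(1-bromoethenyl)-2,2-dimethylcyclobutyl]ethyl}-3-methyloxiran-2-yl]methanol
Conditions: Ti(OiPr)4 (10 mol%), D-(−)-diethyl tartrate (12 mol%), t-BuOOH, 4 Å MS, CH2Cl2, −20 °C
Reagents that add atoms: tert-butyl hydroperoxide, CC(C)(C)OO
Why: Sharpless asymmetric epoxidation with the D-(−)-tartrate delivers oxygen to the face that gives the (2R,3R)-epoxide of a geraniol-type allylic alcohol, which sets C4 as R by reagent control independent of the remote cyclobutane; the 1-bromovinyl alkene is not an allylic alcohol and should not react.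

Step 9
Reactants: 15 [(2R,3R)-3-{2-[(1R,4S)-4-(1-bromoethenyl)-2,2-dimethylcyclobutyl]ethyl}-3-methyloxiran-2-yl]methanol
Product: 16 (2S,3R)-5-[(1R,4S)-4-(1-bromoethenyl)-2,2-dimethylcyclobutyl]-2-ethenyl-3-methylpentane-1,3-diol
Conditions: CH2=CHMgBr, CuI (15 mol%), THF/Et2O, −40 to −10 °C
Reagents that add atoms: vinylmagnesium bromide, C=C[Mg]Br
Why: Copper-catalysed SN2 opening of the 2,3-epoxy alcohol should occur at the secondary carbon C5 (the tertiary C4 is blocked) with inversion, so that the vinyl group (C6=C7) and the tertiary C4–O bond end up anti across the former E-alkene, which is the C4/C5 relationship of the target and sets C5.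

Step 10
Reactants: 16 (2S,3R)-5-[(1R,4S)-4-(1-bromoethenyl)-2,2-dimethylcyclobutyl]-2-ethenyl-3-methylpentane-1,3-diol
Product: 17 (3R,4R)-6-[(1R,4S)-4-(1-bromoethenyl)-2,2-dimethylcyclobutyl]-3-(iodomethyl)-4-methylhex-1-en-4-ol
Conditions: I2, PPh3, imidazole, CH2Cl2, 0 °C
Reagents that add atoms: iodine, II
Why: Appel iodination converts only the primary alcohol, the tertiary alcohol being too hindered to form an alkoxyphosphonium salt, and no stereocentre is touched.

Step 11
Reactants: 18 (2S)-2-methylbutanoic acid; 19 phloroglucinol (benzene-1,3,5-triol)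
Product: 21 (2S)-2-methyl-1-(2,4,6-trihydroxyphenyl)butan-1-one, via (2S)-2-methylbutanoyl chloride 20 (not isolated)
Conditions: (COCl)2, DMF (cat.), CH2Cl2, 0 °C to rt; then 19, AlCl3, PhNO2/CH2Cl2, 0 °C to rt
Reagents that add atoms: none
Why: Friedel–Crafts C-acylation of the symmetrical, highly nucleophilic phloroglucinol by the acid chloride made in the flask should stop at the mono-acyl product, and the low temperature limits enolisation of the α-stereocentre.

Step 12
Reactants: 21 (2S)-2-methyl-1-(2,4,6-trihydroxyphenyl)butan-1-one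
Product: 22 3,5-dihydroxy-6,6-dimethyl-2-[(2S)-2-methylbutanoyl]cyclohexa-2,4-dien-1-one
Conditions: NaOMe, MeI, MeOH, 0 °C to rt
Reagents that add atoms: iodomethane, CI
Why: Dearomatising double C-methylation of the acylphloroglucinol polyanion at one ring CH gives the gem-dimethyl cyclohexadienone, and the side-chain stereocentre is protected because the polyanion resists a further deprotonation.

Step 13
Reactants: 17 (3R,4R)-6-[(1R,4S)-4-(1-bromoethenyl)-2,2-dimethylcyclobutyl]-3-(iodomethyl)-4-methylhex-1-en-4-ol; 22 3,5-dihydroxy-6,6-dimethyl-2-[(2S)-2-methylbutanoyl]cyclohexa-2,4-dien-1-one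
Product: 24 (2R,3R)-2-{2-[(1R,4S)-4-(1-bromoethenyl)-2,2-dimethylcyclobutyl]ethyl}-3-ethenyl-5-hydroxy-2,8,8-trimethyl-6-[(2S)-2-methylbutanoyl]-3,4-dihydro-2H-chromen-7(8H)-one, via C-alkylated hydroxy trione 23 (not isolated)
Conditions: 22 (excess), NaH (2 equiv per 22), THF/DMPU, 0 °C; 17, 45 °C; then 1 M HCl; TsOH·H2O (cat.), PhMe, 40 °C
Reagents that add atoms: none
Why: The dianion of 22 should react as a soft carbon nucleophile at its only unsubstituted ring carbon (as in its C-methylation) in an SN2 alkylation by the primary iodide, and acid then closes the dihydropyran by hemiketalisation–dehydration of the tertiary alcohol onto the non-chelated ring carbonyl next to the CMe2 carbon, with the C4–O bond and all stereocentres retained.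

Step 14
Reactants: 24 (2R,3R)-2-{2-[(1R,4S)-4-(1-bromoethenyl)-2,2-dimethylcyclobutyl]ethyl}-3-ethenyl-5-hydroxy-2,8,8-trimethyl-6-[(2S)-2-methylbutanoyl]-3,4-dihydro-2H-chromen-7(8H)-one
Product: 26 CNP0591516.2 (target), via bis(9-BBN) alkylborane 25 (not isolated)
Conditions: 9-BBN (3 equiv), THF, 0 °C to rt; then slow addition to PdCl2(dppf) (20 mol%), AsPh3, Cs2CO3, DMF/THF/H2O, 50 °C, ca. 2 mM; 1 M HCl work-up
Reagents that add atoms: none
Why: 9-BBN first converts the chelated enol O–H into its boron chelate (H2 is lost) and then adds anti-Markovnikov to the monosubstituted C6=C7 vinyl group, far faster than to the electron-poor 1-bromovinyl group or the vinylogous acid carbonyls; zerovalent palladium then inserts into the C8–Br bond, the base-activated B-alkyl group transmetalates, and reductive elimination forms C7–C8. The closest known reaction type is the intramolecular B-alkyl Suzuki–Miyaura coupling used for macrocycles and for nine-membered carbocycles fused to six-membered oxacycles. The nine-membered ring is closed by C(sp3)–C(sp2) bond formation from a ten-membered palladacycle, and the alkene C8=C12 stays exocyclic to the new ring. No stereocentre is created; C1, C9, C4 and C5 are already fixed and none is epimerisable under the conditions. The step needs cyclisation to win over oligomerisation, β-hydride elimination and protodeboronation, which slow addition at high dilution, the large-bite-angle dppf ligand with AsPh3, and the gauche arrangement of the two chains enforced by the trans-fused dihydropyran and the trans-cyclobutane should secure. Mild acidic work-up releases the enol from its boron chelate.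

Compound list
1 | cyclohex-2-en-1-one | O=C1C=CCCC1 | starting material
2 | 2-methylpropene (isobutene) | CC(C)=C | starting material
3 | (1S,6R)-7,7-dimethylbicyclo[4.2.0]octan-2-one (trans-fused photoadduct, not isolated) | O=C1CCC[C@@H]2[C@@H]1CC2(C)C | intermediate
4 | (1R,6R)-7,7-dimethylbicyclo[4.2.0]octan-2-one (cis-fused) | O=C1CCC[C@@H]2[C@H]1CC2(C)C | intermediate
5 | lithium (1R,6R)-7,7-dimethylbicyclo[4.2.0]oct-2-en-2-olate (not isolated) | [Li]OC1=CCC[C@@H]2[C@H]1CC2(C)C | intermediate
6 | (1R,6R)-7,7-dimethylbicyclo[4.2.0]oct-2-en-2-yl trifluoromethanesulfonate | O=S(=O)(OC1=CCC[C@@H]2[C@H]1CC2(C)C)C(F)(F)F | intermediate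
7 | (1R,6R)-2,7,7-trimethylbicyclo[4.2.0]oct-2-ene | CC1=CCC[C@@H]2[C@H]1CC2(C)C | intermediate
8 | secondary ozonide (1,2,4-trioxolane across the former C2=C3 bond) of 7 (not isolated) | CC12OOC(O2)CC[C@@H]3[C@H]1CC3(C)C | intermediate
9 | 3-[(1R,4R)-4-acetyl-2,2-dimethylcyclobutyl]propanal (cis) | O=CCC[C@@H]1[C@H](C(C)=O)CC1(C)C | intermediate
10 | 1-[(1R,2R)-2-(but-3-yn-1-yl)-3,3-dimethylcyclobutyl]ethan-1-one (cis, not isolated) | C#CCC[C@@H]1[C@H](C(C)=O)CC1(C)C | intermediate
11 | 1-[(1S,2R)-2-(but-3-yn-1-yl)-3,3-dimethylcyclobutyl]ethan-1-one (trans) | C#CCC[C@@H]1[C@@H](C(C)=O)CC1(C)C | intermediate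
12 | (1S,2R)-1-(1-bromoethenyl)-2-(but-3-yn-1-yl)-3,3-dimethylcyclobutane | C#CCC[C@@H]1[C@@H](C(Br)=C)CC1(C)C | intermediate
13 | dimethyl{(1E)-4-[(1R,4S)-4-(1-bromoethenyl)-2,2-dimethylcyclobutyl]-2-methylbut-1-en-1-yl}alumane (not isolated) | C[Al](C)/C=C(\C)CC[C@@H]1[C@@H](C(Br)=C)CC1(C)C | intermediate
14 | (2E)-5-[(1R,4S)-4-(1-bromoethenyl)-2,2-dimethylcyclobutyl]-3-methylpent-2-en-1-ol | OC/C=C(\C)CC[C@@H]1[C@@H](C(Br)=C)CC1(C)C | intermediate
15 | [(2R,3R)-3-{2-[(1R,4S)-4-(1-bromoethenyl)-2,2-dimethylcyclobutyl]ethyl}-3-methyloxiran-2-yl]methanol | OC[C@H]1O[C@]1(C)CC[C@@H]1[C@@H](C(Br)=C)CC1(C)C | intermediate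
16 | (2S,3R)-5-[(1R,4S)-4-(1-bromoethenyl)-2,2-dimethylcyclobutyl]-2-ethenyl-3-methylpentane-1,3-diol | C=C[C@@H](CO)[C@](C)(O)CC[C@@H]1[C@@H](C(Br)=C)CC1(C)C | intermediate
17 | (3R,4R)-6-[(1R,4S)-4-(1-bromoethenyl)-2,2-dimethylcyclobutyl]-3-(iodomethyl)-4-methylhex-1-en-4-ol | C=C[C@@H](CI)[C@](C)(O)CC[C@@H]1[C@@H](C(Br)=C)CC1(C)C | intermediate
18 | (2S)-2-methylbutanoic acid | OC(=O)[C@@H](C)CC | starting material
19 | phloroglucinol (benzene-1,3,5-triol) | Oc1cc(O)cc(O)c1 | starting material
20 | (2S)-2-methylbutanoyl chloride (not isolated) | ClC(=O)[C@@H](C)CC | intermediate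
21 | (2S)-2-methyl-1-(2,4,6-trihydroxyphenyl)butan-1-one | O=C(c1c(O)cc(O)cc1O)[C@@H](C)CC | intermediate
22 | 3,5-dihydroxy-6,6-dimethyl-2-[(2S)-2-methylbutanoyl]cyclohexa-2,4-dien-1-one | O=C1C(C(=O)[C@@H](C)CC)=C(O)C=C(O)C1(C)C | intermediate
23 | 4-{(2R,3R)-5-[(1R,4S)-4-(1-bromoethenyl)-2,2-dimethylcyclobutyl]-2-ethenyl-3-hydroxy-3-methylpentyl}-3,5-dihydroxy-6,6-dimethyl-2-[(2S)-2-methylbutanoyl]cyclohexa-2,4-dien-1-one (not isolated) | C=C[C@@H](CC1=C(O)C(C)(C)C(=O)C(C(=O)[C@@H](C)CC)=C1O)[C@](C)(O)CC[C@@H]1[C@@H](C(Br)=C)CC1(C)C | intermediate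
24 | (2R,3R)-2-{2-[(1R,4S)-4-(1-bromoethenyl)-2,2-dimethylcyclobutyl]ethyl}-3-ethenyl-5-hydroxy-2,8,8-trimethyl-6-[(2S)-2-methylbutanoyl]-3,4-dihydro-2H-chromen-7(8H)-one | C=C[C@H]1CC2=C(O[C@]1(C)CC[C@@H]1[C@@H](C(Br)=C)CC1(C)C)C(C)(C)C(=O)C(C(=O)[C@@H](C)CC)=C2O | intermediate
25 | 24 with the vinyl group converted into a 2-(9-borabicyclo[3.3.1]nonan-9-yl)ethyl group (boron on C7) and the enol oxygen bound to a second 9-BBN unit (not isolated) | B1(C2CCCC1CCC2)CC[C@H]3CC4=C(O[C@]3(C)CC[C@@H]5[C@@H](C(Br)=C)CC5(C)C)C(C)(C)C(=O)C(C(=O)[C@@H](C)CC)=C4OB6C7CCCC6CCC7 | intermediate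
26 | CNP0591516.2: (1R,4R,5S,9S)-caryophyllane (exocyclic C8=CH2) fused through C4–O and C5–C1' to the dihydropyran of the 5-hydroxy-8,8-dimethyl-6-[(2S)-2-methylbutanoyl]chromen-7-one unit | C=C1CC[C@H]2CC3=C(O[C@]2(C)CC[C@@H]2[C@@H]1CC2(C)C)C(C)(C)C(=O)C(C(=O)[C@@H](C)CC)=C3O | target

Total step count: 14. Longest linear sequence: 12 steps (steps 1 to 10, then 13 and 14); steps 11 and 12 form the two-step side branch to 22.

Steps most likely to fail

Step 14 (ring closure). Oligomerisation at the expense of cyclisation, β-hydride elimination or protodeboronation of the alkylpalladium/alkylborane species, or reduction of ring A carbonyls by the excess 9-BBN may prevent formation of the nine-membered ring. The fallback sets out from 24 and closes the same C7–C8 bond by a different reaction. Hydroboration with 9-BBN and oxidative work-up (NaBO3·4H2O) should give the C7 primary alcohol F1, and Parikh–Doering oxidation (SO3·pyridine, DMSO, iPr2NEt) the C7 aldehyde F2. An intramolecular Nozaki–Hiyama–Kishi reaction (CrCl2, NiCl2 cat., DMSO, high dilution) between the aldehyde and the 1-bromovinyl group should then close the nine-membered ring to the C7 allylic alcohol F3 (either epimer serves). Methyl chloroformate/pyridine converts it into the bis(methyl carbonate) F4 (allylic carbonate and enol carbonate). Palladium-catalysed formate reduction of the Tsuji–Trost type (Pd(OAc)2, PBu3, HCO2NH4) delivers hydride to the more substituted allyl terminus C7 and keeps the exocyclic methylene; methanolic K2CO3 in the work-up cleaves the enol carbonate. The fallback comes back to the route at 26.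

Step 13 (union with ring A and pyran closure). O-alkylation of the ambident dianion, slow SN2 displacement at the β-branched primary iodide with competing elimination to a diene, or closure of the pyran onto the other ring carbonyl may erode the step. The fallback sets out from 16. Selective oxidation of the primary alcohol (TEMPO, PhI(OAc)2, CH2Cl2) should give the β-hydroxy aldehyde F5, which is used at once in a three-component reductive alkylation of 22 (Knoevenagel condensation, then conjugate reduction of the alkylidene trione by Hantzsch ester, L-proline cat., CH2Cl2, 0 °C). This comes back to the route at 23, which is cyclised to 24 by the acid treatment of step 13.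

Step 6 (bromoalkene). Elimination of the gem-dibromide towards the ring, epimerisation at C9, or addition of HBr to the alkyne may lower the yield and regiochemical purity. The fallback sets out from 11. Regiodefined kinetic enolisation at the methyl group (KN(SiMe3)2, 2.2 equiv, THF, −78 °C; the alkyne C–H is deprotonated as well and restored on work-up) and trapping with PhNTf2 should give the enol triflate F6. Nickel-catalysed triflate-to-bromide exchange (Ni(OAc)2·4H2O, 1,5-cyclooctadiene, Zn cat., LiBr, DMA/THF, rt) then comes back to the route at 12.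

Further compounds
F1 | step 14 | (2R,3R)-2-{2-[(1R,4S)-4-(1-bromoethenyl)-2,2-dimethylcyclobutyl]ethyl}-5-hydroxy-3-(2-hydroxyethyl)-2,8,8-trimethyl-6-[(2S)-2-methylbutanoyl]-3,4-dihydro-2H-chromen-7(8H)-one | OCC[C@H]1CC2=C(O[C@]1(C)CC[C@@H]1[C@@H](C(Br)=C)CC1(C)C)C(C)(C)C(=O)C(C(=O)[C@@H](C)CC)=C2O
F2 | step 14 | the corresponding C7 aldehyde (2-oxoethyl group at C5 of the terpenoid part) | O=CC[C@H]1CC2=C(O[C@]1(C)CC[C@@H]1[C@@H](C(Br)=C)CC1(C)C)C(C)(C)C(=O)C(C(=O)[C@@H](C)CC)=C2O
F3 | step 14 | 7-hydroxy derivative of 26 (allylic alcohol next to the exocyclic methylene, either C7 epimer) | C=C1C(O)C[C@H]2CC3=C(O[C@]2(C)CC[C@@H]2[C@@H]1CC2(C)C)C(C)(C)C(=O)C(C(=O)[C@@H](C)CC)=C3O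
F4 | step 14 | bis(methyl carbonate) of F3 (C7 allylic carbonate and enol carbonate) | C=C1C(OC(=O)OC)C[C@H]2CC3=C(O[C@]2(C)CC[C@@H]2[C@@H]1CC2(C)C)C(C)(C)C(=O)C(C(=O)[C@@H](C)CC)=C3OC(=O)OC
F5 | step 13 | (2R,3R)-5-[(1R,4S)-4-(1-bromoethenyl)-2,2-dimethylcyclobutyl]-2-ethenyl-3-hydroxy-3-methylpentanal | C=C[C@@H](C=O)[C@](C)(O)CC[C@@H]1[C@@H](C(Br)=C)CC1(C)C
F6 | step 6 | 1-[(1S,2R)-2-(but-3-yn-1-yl)-3,3-dimethylcyclobutyl]ethenyl trifluoromethanesulfonate | C#CCC[C@@H]1[C@@H](C(OS(=O)(=O)C(F)(F)F)=C)CC1(C)C
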